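At early times we read the feed from the solid: target plus dissolved substrate at the first reading of each run.

| flask | solid substrate | coupling partner | remark | time |
|---|---|---|---|---|
| winter | 9.4 mM | 35 mM | run made earlier |  |
| noon | 21 mM | 35 mM | run made earlier |  |
| flask | 14 mM | 35.0 mM |  | 20 h |

| run | time / h | target / % | dissolved substrate / % |
|---|---|---|---|
| winter | 2.00 | 3.6 | 14.6 |
| winter | 6.00 | 15.9 | 20.5 |
| winter | 10.0 | 34.1 | 21.4 |
| winter | 15.0 | 50.9 | 4.9 |
| noon | 1.33 | 0.8 | 4.3 |
| noon | 3.00 | 1.1 | 7.6 |
| noon | 6.00 | 3.4 | 8.8 |
| noon | 15.0 | 8.9 | 11.5 |

(readings scatter by 0.5 percentage points)

- amount of target at 20 h, in percent of the solid substrate charged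
- concentration of dissolved substrate in solution at 20 h, in percent of saturation

- in percentages every species weighs as the solid substrate in it: one side product A or side product B counts as two
- as a solid, counted per litre of solution: solid substrate
- candidate steps: 2 dissolved substrate -> side product A; solid substrate <-> dissolved substrate; solid substrate + target -> side product B; coupling partner <-> dormant form; dissolved substrate + coupling partner -> target
- at the start none of the solid substrate is in solution
- dissolved substrate means what is dissolved; the solid is not counted in it

Column against column, the first rows give 0.855 mM h⁻¹ in the winter run and 0.805 mM h⁻¹ in the noon run, though noon charged more solid. So in these two readings the feed does not follow the charge, and we take 0.830 mM h⁻¹. By this count the solid lasts 11.3 h in the winter run and 25.3 h in the noon run. The step to side product B can shorten that.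

The last rows agree. The noon run, inside its count, still climbs to 11.5 % dissolved substrate. The winter run, whose count ends between 10.0 h and 15.0 h, loses 16 percentage points of dissolved substrate over those readings, while target gains 17 points. So the end state is plain: once the solid ends, target plus dissolved substrate is target's ceiling.

Those rows give 2.35 h as a reading of the time in which c(dissolved substrate) halves once no solid feeds it, our tail half-life, pseudo-first-order while coupling partner stays in excess. Our count ends the solid between those rows, so some feed may stand in this reading.

In the asked flask the solid lasts 16.9 h by our count, which leaves 3.10 h of tail. Taking the winter reading of 2.01 mM at 10.0 h as the level where the tail begins, we expect 0.797 mM still dissolved in the asked flask, so our estimate puts target 5.69 % of the charge below its ceiling.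

The forecast gives 34 % of target and 7 % of saturation, and says “solid lasts until about 15 h”, against our 16.9 h.

The flask gives 36.2 % and 7.04 %.

    2 dissolved substrate → side product A (k = 3.70 L mol⁻¹ h⁻¹)
    solid substrate ⇌ dissolved substrate, rate k2*(cs2 - [dissolved substrate]) while solid is left; crystals form when [dissolved substrate] > cs2 (solubility = 5.90 mM, k = 0.180 h⁻¹)
    solid substrate + target → side product B (k = 60.0 L mol⁻¹ h⁻¹)
    coupling partner ⇌ dormant form (K = 0.150, k = 6.80 h⁻¹)
    dissolved substrate + coupling partner → target (k = 11.0 L mol⁻¹ h⁻¹)

At 20 h the flask's dissolved substrate has a half-life of 2.8 h by coupling, short against the run time, and 2.97 % is still dissolved, which puts the ceiling at 39.2 %. Some 76.6 of our tail half-lives later, the flask holds 39.1 %. For the winter run, the same reckoning from its reading at 15.0 h gives 54.7 % at 20 h, and that run then holds 54.4 %.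

The data stem from a simulated flask from invented constants; noise was put on by code.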